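**Plan**
- Retrosynthesis first cuts the two aryl–CH2 bonds of the bridge (ring A–CH2 by quinone methide capture, ring B–CH2 by aminomethylation) and the aryl–acyl bond of ring A, giving two propiophenone monomers.
- In ring B, two ring bonds are then cut: bridge-bearing carbon to the neighbouring C–OH, and propionyl-bearing carbon to the C–OH next to the methyl group.
- What allows this: ring B carries oxygen on three alternate carbons with methyl, bridge CH2 and propionyl on the carbons between them. This maps onto a 1,1,3-trioxygenated 2-methylbutadiene plus an alkyne with an alkoxy group on one carbon and the propionyl group on the other.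
- Forward: diene (steps 1–2) and ynone (step 3) are made separately; ring B is closed by cycloaddition and aromatization (step 4), de-ethylated (step 5) and aminomethylated (step 6); ring A comes from a Friedel–Crafts acylation (step 7); the rings are joined last (step 8).
- Stereochemistry: the target has no stereocentre, so none has to be set.

Key step: step 4

Remark: compounds 1, 2, 9 and 11 carry a stereocentre only transiently and are racemic; diene 5 is used as a mixture of ketene acetal geometries, which converge on aromatization.

**Step 1**
Reactants: 1 methyl 2-methyl-3-oxobutanoate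
Product: 3 methyl (E)-3-methoxy-2-methylbut-2-enoate, via dimethyl ketal 2 (not isolated)
Conditions: HC(OMe)3, cat. H2SO4, MeOH, rt; then distillation (loss of MeOH)
Reagents that add atoms: trimethyl orthoformate, COC(OC)OC
Why: Acid-catalysed ketalization of the ketone of a β-keto ester with the orthoformate and loss of methanol from ketal 2 should give the conjugated β-methoxy enoate (enol ether formation via the ketal), expected mainly as the E isomer; the geometry does not matter later because this double bond becomes the central single bond of the diene.

**Step 2**
Reactants: 3 methyl (E)-3-methoxy-2-methylbut-2-enoate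
Product: 5 [(1,3-dimethoxy-2-methylbuta-1,3-dien-1-yl)oxy]trimethylsilane, via lithium dienolate 4 (not isolated)
Conditions: LiN(i-Pr)2, THF, −78 °C; then Me3SiCl, −78 °C → rt; pentane, filtration, Kugelrohr distillation
Reagents that add atoms: chlorotrimethylsilane, C[Si](C)(C)Cl
Why: With no α-hydrogen available, LiN(i-Pr)2 should remove a γ-hydrogen from the C4 methyl group and the extended enolate 4 is silylated on oxygen by the hard silyl chloride, the standard preparation of Brassard-type vinylogous silyl ketene acetals (dienolate O-silylation).

**Step 3**
Reactants: 6 ethoxyethyne (ethoxyacetylene); 7 N-methoxy-N-methylpropanamide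
Product: 10 1-ethoxypent-1-yn-3-one, via lithium ethoxyacetylide 8 (not isolated), via tetrahedral lithium adduct 9 (not isolated)
Conditions: n-BuLi, THF, −78 °C; then 7, −78 → −20 °C; then H2O (pH 7 phosphate buffer), 0 °C
Reagents that add atoms: none
Why: Weinreb ketone synthesis: acetylide 8 adds once to the N-methoxy-N-methyl amide and the chelated adduct 9 should survive until the quench, so over-addition is avoided, while a cold neutral quench spares the acid-sensitive ynol ether.

**Step 4**
Reactants: 5 [(1,3-dimethoxy-2-methylbuta-1,3-dien-1-yl)oxy]trimethylsilane; 10 1-ethoxypent-1-yn-3-one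
Product: 13 1-(6-ethoxy-2-hydroxy-4-methoxy-3-methylphenyl)propan-1-one, via cycloadduct 11 (not isolated), via aryl silyl ether 12 (not isolated)
Conditions: 5 (1.5 equiv), PhMe, 0 °C → rt (50 °C if conversion stalls); then 1 M HCl, THF, rt
Reagents that add atoms: none
Why: Proposed new method: the electron-rich CH2 terminus (C4) of diene 5 should attack the ethoxy-bearing β-carbon of the push–pull ynone 10 while the ketene acetal carbon (C1) bonds to the α-carbon, either in a concerted but strongly asynchronous (4+2) cycloaddition or, at the stepwise limit, by vinylogous Mukaiyama–Michael addition followed by 6-exo-trig collapse of the allenolate carbon onto the silyloxy(methoxy)carbenium ion, both leading to cyclohexa-1,4-diene 11. The closest known reaction type is the Diels–Alder addition and aromatization of 1,1,3-trioxygenated (Brassard-type) dienes with acetylenic ketones and esters to give resorcinol derivatives; a 1-alkoxyalkynone has not served as the two-carbon partner. Adduct 11 should lose methanol across the acetal carbon and the ring CH2 to give aryl silyl ether 12, which the acidic work-up cleaves to phenol 13; the benzene ring is thus closed in an intermolecular (4+2) mode and no stereocentre remains. The step needs head-to-tail regiochemistry and C1/C4 reactivity of the diene: the ketone keeps the β-carbon of the alkyne electrophilic despite the ethoxy donor, the largest HOMO coefficient of the diene lies on the CH2 terminus, the 2-methyl group hinders attack through C2, and the absence of a Lewis acid disfavours aldol or hetero-Diels–Alder attack at the ketone. The methoxy group comes from the vinylogous ester oxygen of the diene, so its place between the methyl group and the free ring CH is fixed by construction, and the propionyl group lands between two oxygens as ring B requires.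

**Step 5**
Reactants: 13 1-(6-ethoxy-2-hydroxy-4-methoxy-3-methylphenyl)propan-1-one
Product: 15 1-(2,6-dihydroxy-4-methoxy-3-methylphenyl)propan-1-one, via bis(dichloroboryl) ether 14 (not isolated)
Conditions: BCl3 (3 equiv), CH2Cl2, −78 °C → rt; then ice-water
Reagents that add atoms: none
Why: Chelation-directed dealkylation of an aryl alkyl ether ortho to a carbonyl group by BCl3: boron held between the ketone and the ortho oxygens activates only the ethoxy group, chloride removes the ethyl group as chloroethane, and the para methoxy group, which cannot join the chelate, should survive.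

**Step 6**
Reactants: 15 1-(2,6-dihydroxy-4-methoxy-3-methylphenyl)propan-1-one
Product: 16 1-{3-[(dimethylamino)methyl]-2,6-dihydroxy-4-methoxy-5-methylphenyl}propan-1-one
Conditions: Me2N=CH2+ I− (1.3 equiv), Et3N, CH2Cl2, 0 °C → rt
Reagents that add atoms: N,N-dimethylmethylideneammonium iodide (Eschenmoser's salt), C=[N+](C)C.[I-]
Why: Phenol Mannich reaction with a preformed iminium salt at the only unsubstituted ring carbon, which is activated by an ortho hydroxyl, an ortho methoxy and a para hydroxyl group; the absence of free formaldehyde should suppress diarylmethane formation.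

**Step 7**
Reactants: 17 2-methylbenzene-1,3,5-triol (2,4,6-trihydroxytoluene)
Product: 18 1-(2,4,6-trihydroxy-3-methylphenyl)propan-1-one
Conditions: EtCOCl (1.1 equiv), AlCl3 (3.5 equiv), PhNO2/CH2Cl2, 0 → 50 °C; then ice, 2 M HCl
Reagents that add atoms: propanoyl chloride, CCC(=O)Cl
Why: Friedel–Crafts C-acylation of a phloroglucinol; the two free ring positions of 17 are equivalent by symmetry, so a single monoketone should form, and the first acyl group deactivates the ring towards a second.

**Step 8**
Reactants: 16 1-{3-[(dimethylamino)methyl]-2,6-dihydroxy-4-methoxy-5-methylphenyl}propan-1-one; 18 1-(2,4,6-trihydroxy-3-methylphenyl)propan-1-one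
Product: 20 1-{3-[(2,4-dihydroxy-6-methoxy-5-methyl-3-propanoylphenyl)methyl]-2,4,6-trihydroxy-5-methylphenyl}propan-1-one, via quinone methide 19 (not isolated)
Conditions: 18 (2 equiv), 1,4-dioxane, 100 °C, N2 stream
Reagents that add atoms: none
Why: Thermal loss of dimethylamine from the phenolic Mannich base should give ortho-quinone methide 19, which is captured by conjugate (Friedel–Crafts-type Michael) addition of the only free ring carbon of phloroglucinol 18 and re-aromatizes, the usual way to methylene-bridged bis-acylphloroglucinols; both rings are then fully substituted, so no further alkylation can follow.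

**Compound list**
1 | methyl 2-methyl-3-oxobutanoate (racemic) | CC(=O)C(C)C(=O)OC | starting material
2 | methyl 3,3-dimethoxy-2-methylbutanoate (racemic) | CC(OC)(OC)C(C)C(=O)OC | intermediate
3 | methyl (E)-3-methoxy-2-methylbut-2-enoate | C/C(OC)=C(/C)C(=O)OC | intermediate
4 | lithium 1,3-dimethoxy-2-methylbuta-1,3-dien-1-olate | COC([O-])=C(C)C(OC)=C.[Li+] | intermediate
5 | [(1,3-dimethoxy-2-methylbuta-1,3-dien-1-yl)oxy]trimethylsilane (mixture of ketene acetal geometries) | COC(O[Si](C)(C)C)=C(C)C(OC)=C | intermediate
6 | ethoxyethyne | CCOC#C | starting material
7 | N-methoxy-N-methylpropanamide | CCC(=O)N(C)OC | starting material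
8 | lithium ethoxyacetylide | CCOC#C[Li] | intermediate
9 | lithium 1-ethoxy-3-[methoxy(methyl)amino]pent-1-yn-3-olate (racemic) | CCOC#CC(CC)([O-])N(C)OC.[Li+] | intermediate
10 | 1-ethoxypent-1-yn-3-one | CCOC#CC(=O)CC | intermediate
11 | 1-{2-ethoxy-4,6-dimethoxy-5-methyl-6-[(trimethylsilyl)oxy]cyclohexa-1,4-dien-1-yl}propan-1-one (racemic) | CCC(=O)C1=C(OCC)CC(OC)=C(C)C1(OC)O[Si](C)(C)C | intermediate
12 | 1-{6-ethoxy-4-methoxy-3-methyl-2-[(trimethylsilyl)oxy]phenyl}propan-1-one | CCC(=O)c1c(O[Si](C)(C)C)c(C)c(OC)cc1OCC | intermediate
13 | 1-(6-ethoxy-2-hydroxy-4-methoxy-3-methylphenyl)propan-1-one | CCC(=O)c1c(O)c(C)c(OC)cc1OCC | intermediate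
14 | [(5-methoxy-4-methyl-2-propanoyl-1,3-phenylene)bis(oxy)]bis(dichloroborane) | CCC(=O)c1c(OB(Cl)Cl)c(C)c(OC)cc1OB(Cl)Cl | intermediate
15 | 1-(2,6-dihydroxy-4-methoxy-3-methylphenyl)propan-1-one | CCC(=O)c1c(O)c(C)c(OC)cc1O | intermediate
16 | 1-{3-[(dimethylamino)methyl]-2,6-dihydroxy-4-methoxy-5-methylphenyl}propan-1-one | CCC(=O)c1c(O)c(C)c(OC)c(CN(C)C)c1O | intermediate
17 | 2-methylbenzene-1,3,5-triol | Cc1c(O)cc(O)cc1O | starting material
18 | 1-(2,4,6-trihydroxy-3-methylphenyl)propan-1-one | CCC(=O)c1c(O)cc(O)c(C)c1O | intermediate
19 | 3-hydroxy-5-methoxy-4-methyl-6-methylidene-2-propanoylcyclohexa-2,4-dien-1-one | CCC(=O)C1=C(O)C(C)=C(OC)C(=C)C1=O | intermediate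
20 | 1-{3-[(2,4-dihydroxy-6-methoxy-5-methyl-3-propanoylphenyl)methyl]-2,4,6-trihydroxy-5-methylphenyl}propan-1-one | CCC(=O)c1c(O)c(C)c(O)c(Cc2c(O)c(C(=O)CC)c(O)c(C)c2OC)c1O | target

**Step count**
Total: 8 steps. Longest linear sequence: 6 steps (1, 2, 4, 5, 6, 8).

**Steps most likely to fail**

Step 4. The ethoxy donor may slow the cycloaddition so far that the diene hydrolyses first. The ynol ether may also lose ethylene thermally, or the reaction may stop at an open-chain conjugate adduct. The fallback uses known chemistry and sets out from ketone 18. One equivalent of dimethyl sulfate with K2CO3 in acetone should methylate mainly the para hydroxyl group, the most acidic one and the one not hydrogen-bonded to the ketone (regioselective mono-O-alkylation of an acylphloroglucinol). This makes no new compound (F0), bypasses steps 1 to 5 and comes back to the route at 15.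

Step 8. Amine loss may need temperatures at which the quinone methide is consumed unproductively (O-alkylation, oligomerization), or at which the liberated amine exchanges the methylene bridge between rings and gives symmetrical dimers. The fallback reverses the roles of the two rings and sets out from 18. Aminomethylation of 18 with Me2N=CH2+ I− and Et3N in CH2Cl2 should give 1-{3-[(dimethylamino)methyl]-2,4,6-trihydroxy-5-methylphenyl}propan-1-one F1. Its benzylic carbon lies between two hydroxyl groups, so it should release 3,5-dihydroxy-2-methyl-6-methylidene-4-propanoylcyclohexa-2,4-dien-1-one F2 under milder heating. Capture of F2 by the free ring carbon of 15 comes back to the route at 20.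

Step 3. The N,O-dimethylhydroxylamine or water set free at the quench may add to the electrophilic ynone, or the acylation may stay incomplete. The fallback changes the oxidation level of the electrophile and sets out from 6 by way of acetylide 8. Addition to propanal in THF at −78 °C should give lithium 1-ethoxypent-1-yn-3-olate F3 and, after a neutral quench, 1-ethoxypent-1-yn-3-ol F4. Oxidation of this propargylic alcohol with activated MnO2 in CH2Cl2 under neutral conditions, which should avoid Meyer–Schuster rearrangement, comes back to the route at 10.

**Further compounds**
F0 | step 4 | none | none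
F1 | step 8 | 1-{3-[(dimethylamino)methyl]-2,4,6-trihydroxy-5-methylphenyl}propan-1-one | CCC(=O)c1c(O)c(CN(C)C)c(O)c(C)c1O
F2 | step 8 | 3,5-dihydroxy-2-methyl-6-methylidene-4-propanoylcyclohexa-2,4-dien-1-one | CCC(=O)C1=C(O)C(=C)C(=O)C(C)=C1O
F3 | step 3 | lithium 1-ethoxypent-1-yn-3-olate (racemic) | CCOC#CC([O-])CC.[Li+]
F4 | step 3 | 1-ethoxypent-1-yn-3-ol (racemic) | CCOC#CC(O)CC
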